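**Strategy.** The route rests on cutting the γ-lactone (ring atoms O–C7–C8–C17–C19, briarane numbering) back to an enol ether C7=C8–O and acrylic acid. A photoredox polar radical crossover cycloaddition joins the carboxyl oxygen to C7 and the acrylate α-carbon (C17) to C8 in one operation, delivering the tertiary C8 oxygen, the C17 methyl group and three stereocentres. The precursor is a cyclic di-tert-butylsilylene enol ether (six-membered ring O6–C6–C7=C8–O8–Si) of a seco β-hydroxy ketone that already carries the cyclohexane unit; its C6 stereocentre and the ring enforce the C7/C8 configuration. A B-alkyl Suzuki macrocyclisation (C4–C5) then closes the ten-membered ring, and C6–O is exchanged for chloride.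

Key step: step 11

Remark: atoms are named by briarane numbering (C1 quaternary methyl carbon, C2–C10 ten-membered ring, C11–C14 cyclohexane, C16 exocyclic methylene, C17/C18/C19 lactone α-carbon, its methyl and its carbonyl, C20 epoxide CH2); the absolute configuration is that of the target SMILES.

Step 1
Reactants: 1 (E)-but-2-enal (crotonaldehyde)
Product: 2 (E)-1-(triisopropylsilyloxy)buta-1,3-diene
Conditions: TIPSOTf, Et3N, Et2O, 0 → 23 °C
Reagents that add atoms: triisopropylsilyl triflate, CC(C)[Si](OS(=O)(=O)C(F)(F)F)(C(C)C)C(C)C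
Why: Vinylogous enol silylation (O-silylation of the enal, γ-deprotonation by Et3N) gives the silyl dienol ether, the (E)-isomer being favoured.

Step 2
Reactants: 2 (E)-1-(triisopropylsilyloxy)buta-1,3-diene; 3 ethyl (E)-3-methyl-4-oxobut-2-enoate
Product: 4 ethyl (1S,2R,3S)-2-formyl-2-methyl-3-(triisopropylsilyloxy)cyclohex-4-ene-1-carboxylate
Conditions: (R)-B-(o-tolyl)diphenylprolinol oxazaborolidine (20 mol%), Tf2NH (18 mol%), CH2Cl2, −78 → −40 °C
Reagents that add atoms: none
Why: Catalytic asymmetric Diels–Alder reaction in which the cationic oxazaborolidine binds the formyl group, the silyloxy terminus bonds to the formyl-bearing carbon (ortho rule, C1–C14), endo orientation of CHO puts OTIPS cis to CHO (C14), the (E)-dienophile puts the ester trans to CHO (C10), and the catalyst face sets the absolute configuration (the antipodal catalyst is the remedy if the sense is opposite).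

Step 3
Reactants: 4 Diels–Alder adduct
Product: 5 ethyl (1S,2R,3S)-2-formyl-3-hydroxy-2-methylcyclohex-4-ene-1-carboxylate
Conditions: HF·pyridine, pyridine, THF, 0 → 23 °C
Reagents that add atoms: none
Why: Fluoride-driven Si–O cleavage under non-basic conditions, so the β-hydroxy aldehyde (no α-hydrogen) neither epimerises nor undergoes retro-aldol cleavage.

Step 4
Reactants: 5 β-hydroxy aldehyde
Product: 7 trans-fused vinyl γ-lactone, via diol ester 6 (not isolated)
Conditions: vinylMgBr (2.5 equiv), THF, −78 °C; aq NH4Cl; then PPTS (cat.), PhMe, 60 °C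
Reagents that add atoms: vinylmagnesium bromide, C=C[Mg]Br
Why: Chelation-controlled Grignard addition in which the magnesium alkoxide of the cis β-hydroxyl and the aldehyde form a six-membered chelate attacked on the face flanked by the C1 methyl group (anti to C10), giving the 1,3-anti diol and setting C2, after which the new hydroxyl lactonises onto the trans-disposed ester (acid-catalysed transesterification).

Step 5
Reactants: 7 trans-fused vinyl γ-lactone
Product: 8 1-ethoxyvinyl ketone diol (open form of its lactol)
Conditions: ethyl vinyl ether, t-BuLi, THF, −78 → 0 °C; then 7, −78 °C; aq NH4Cl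
Reagents that add atoms: ethyl vinyl ether (used as 1-ethoxyvinyllithium), C=COCC
Why: Addition of an acyl anion equivalent to a lactone, which stops after one addition because the tetrahedral lithium hemiketal is stable at −78 °C.

Step 6
Reactants: 8 1-ethoxyvinyl ketone diol
Product: 9 triol enol ether
Conditions: NaBH4, CeCl3·7H2O, MeOH, −78 → −40 °C
Reagents that add atoms: none
Why: Luche 1,2-reduction under Felkin–Anh control, hydride attacking the C9 ketone anti to the quaternary C1 substituent of the adjacent stereocentre C10, which sets C9.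

Step 7
Reactants: 9 triol enol ether
Product: 11 triacetoxy methyl ketone, via triacetate enol ether 10 (not isolated)
Conditions: Ac2O, DMAP, pyridine, CH2Cl2, 23 °C; then 1 M HCl, THF, 0 °C
Reagents that add atoms: acetic anhydride, CC(=O)OC(C)=O; water, O
Why: DMAP-catalysed acetylation of the three secondary alcohols (C2, C9, C14), then acid hydrolysis of the enol ether to the methyl ketone (C8=O, C7 methyl).

Step 8
Reactants: 12 acrolein
Product: 14 2-bromoacrolein, via 2,3-dibromopropanal 13 (not isolated)
Conditions: Br2, CH2Cl2, −78 °C; then Et3N, −78 → 0 °C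
Reagents that add atoms: bromine, BrBr
Why: Bromine addition to the alkene, then E1cB loss of HBr from the α-position, gives the α-bromo enal.

Step 9
Reactants: 11 triacetoxy methyl ketone; 14 2-bromoacrolein
Product: 15 (6R)-β-hydroxy ketone with 1-bromovinyl group
Conditions: (−)-Ipc2BCl, Et3N, Et2O, −78 → 0 °C; 14, −78 → −20 °C; then H2O2, MeOH, pH 7 buffer, 0 °C
Reagents that add atoms: none
Why: Boron aldol reaction of a methyl ketone in which the chloroborane and Et3N enolise the methyl group regioselectively and the isopinocampheyl ligands direct attack on the Re face of the aldehyde (reagent control), setting C6.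

Step 10
Reactants: 15 (6R)-β-hydroxy ketone
Product: 16 cyclic silyl enol ether (2,2-di-tert-butyl-4H-1,3,2-dioxasiline)
Conditions: t-Bu2Si(OTf)2, Et3N, CH2Cl2, 0 → 23 °C
Reagents that add atoms: di-tert-butylsilyl bis(triflate), CC(C)(C)[Si](OS(=O)(=O)C(F)(F)F)(OS(=O)(=O)C(F)(F)F)C(C)(C)C
Why: Silyl triflate/amine enol silylation made intramolecular, O6-silylation being followed by closure on the ketone oxygen and deprotonation at the unhindered C7 to give the six-membered ring with endocyclic C7=C8.

Step 11
Reactants: 16 cyclic silyl enol ether; 17 acrylic acid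
Product: 18 silylene-bridged α-methyl γ-lactone
Conditions: 17 (3 equiv), 9-mesityl-10-methylacridinium tetrafluoroborate (5 mol%), PhSSPh (10 mol%), 2,6-lutidine (20 mol%), CH2Cl2, 450 nm LEDs, 23 °C
Reagents that add atoms: none
Why: Proposed new method: the excited acridinium oxidises the electron-rich silyl enol ether to its radical cation, acrylic acid adds through oxygen to C7 (the β-carbon), the resulting α-silyloxy C8 radical closes onto the acrylate α-carbon (C17), and the primary C18 radical is reduced to the methyl group by the thiol cocatalyst, which the reduced acridine turns over. The closest known reaction is the acridinium/thiol polar radical crossover cycloaddition of styrenes and trisubstituted alkenes with unsaturated acids to γ-butyrolactones; a silyl enol ether as the alkene partner is the untested element. The lactone ring (O–C7–C8–C17–C19) is closed by 5-exo-trig radical cyclisation after intermolecular C7–O bond formation. C7 is controlled by the C6 stereocentre (the acid adds trans to the bromovinyl group on the six-membered ring), C8 by the ring (only cis fusion of the lactone onto the siladioxane is possible, which places C9 trans to C6), and C17 by the acrylate terminus turning away from the C9 branch (also the thermodynamic, epimerisable arrangement). The step needs site-selective oxidation (the enol ether is by far the most easily oxidised alkene), a radical cation that keeps its silicon (the hindered t-Bu2Si bridge), and 5-exo rather than 6-endo closure, for which only the geometry of the short tether speaks.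

Step 12
Reactants: 18 silylene-bridged α-methyl γ-lactone
Product: 19 enone (C11 ketone, C12=C13)
Conditions: Rh2(cap)4 (1 mol%), t-BuOOH (5 equiv), K2CO3, CH2Cl2, 23 °C
Reagents that add atoms: tert-butyl hydroperoxide, CC(C)(C)OO
Why: Dirhodium caprolactamate/TBHP allylic oxidation in which tert-butylperoxyl radicals abstract hydrogen from the cyclohexene CH2 (C11), the acetoxy group deactivating C14–H and the C13 terminus of the allyl radical, so the peroxide forms at C11 and collapses to the enone.

Step 13
Reactants: 19 enone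
Product: 20 C11 ketone
Conditions: [(Ph3P)CuH]6 (0.4 equiv), H2O (5 equiv), PhMe, 23 °C
Reagents that add atoms: none
Why: Copper hydride conjugate reduction, which delivers hydride only to the enone β-carbon and leaves the isolated alkenes, the vinyl bromide and the esters untouched.

Step 14
Reactants: 20 C11 ketone
Product: 21 11,20-epoxide
Conditions: Me3S+ I−, KHMDS, THF, −20 → 0 °C
Reagents that add atoms: trimethylsulfonium iodide, C[S+](C)C.[I-]
Why: Corey–Chaykovsky epoxidation of the only ketone, in which the axial face of C11 is blocked by the syn-axial C1 methyl group, so the new C–C bond is equatorial and the oxygen axial, as in the target.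

Step 15
Reactants: 21 11,20-epoxide
Product: 22 seco diol (C6–OH, C8–OH)
Conditions: TBAF, AcOH, THF, 0 → 23 °C
Reagents that add atoms: none
Why: Fluoride cleavage of both Si–O bonds of the silylene under buffered conditions that spare the acetates, the lactone and the epoxide.

Step 16
Reactants: 22 seco diol
Product: 23 6-epi chloroacetate
Conditions: ClCH2CO2H, PPh3, DIAD, PhMe, 0 → 23 °C
Reagents that add atoms: chloroacetic acid, OC(=O)CCl
Why: Mitsunobu reaction with an acidic carboxylic acid, giving SN2 inversion at the secondary allylic C6 carbinol while the tertiary C8 hydroxyl is inert.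

Step 17
Reactants: 23 6-epi chloroacetate
Product: 24 6-epi alcohol (seco)
Conditions: NH3 (2 M in MeOH), THF, −20 → 0 °C
Reagents that add atoms: none
Why: Chemoselective aminolysis, the chloroacetate being cleaved far faster than the three acetates, which returns the C6 alcohol with inverted configuration.

Step 18
Reactants: 24 6-epi alcohol (seco)
Product: 26 macrocyclic 6-epi alcohol, via alkylborane 25 (not isolated)
Conditions: 9-BBN (4 equiv), THF, 23 °C; then slow addition to Pd(dppf)Cl2 (15 mol%), AsPh3, Cs2CO3, DMF/THF/H2O, 23 °C, 1 mM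
Reagents that add atoms: none
Why: B-alkyl Suzuki–Miyaura macrocyclisation, anti-Markovnikov hydroboration of the only monosubstituted alkene being followed by intramolecular sp3–sp2 coupling with the vinyl bromide under high dilution to form C4–C5 and the 1,1-disubstituted C5=C16 alkene.

Step 19
Reactants: 26 macrocyclic 6-epi alcohol
Product: 27 CNP0104093.2
Conditions: PPh3, hexachloroacetone, CH2Cl2, 0 °C
Reagents that add atoms: hexachloroacetone, ClC(Cl)(Cl)C(=O)C(Cl)(Cl)Cl
Why: Appel-type chlorination of an allylic alcohol with triphenylphosphine/hexachloroacetone, in which chloride displaces the oxyphosphonium at C6 by SN2 with inversion and without allylic transposition, the second inversion returning the C6 substituent to the position fixed in step 9.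

**Compound list**

1 | (E)-but-2-enal (crotonaldehyde) | C/C=C/C=O | starting material
2 | (E)-1-(triisopropylsilyloxy)buta-1,3-diene | C=C/C=C/O[Si](C(C)C)(C(C)C)C(C)C | intermediate
3 | ethyl (E)-3-methyl-4-oxobut-2-enoate | CCOC(=O)/C=C(\C)C=O | starting material
4 | ethyl (1S,2R,3S)-2-formyl-2-methyl-3-(triisopropylsilyloxy)cyclohex-4-ene-1-carboxylate (CHO cis to OTIPS, trans to CO2Et) | CCOC(=O)[C@H]1CC=C[C@H](O[Si](C(C)C)(C(C)C)C(C)C)[C@]1(C)C=O | intermediate
5 | ethyl (1S,2R,3S)-2-formyl-3-hydroxy-2-methylcyclohex-4-ene-1-carboxylate | CCOC(=O)[C@H]1CC=C[C@H](O)[C@]1(C)C=O | intermediate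
6 | diol ester (vinyl carbinol at C2, 1,3-anti to the ring hydroxyl at C14) | CCOC(=O)[C@H]1CC=C[C@H](O)[C@]1(C)[C@@H](O)C=C | intermediate
7 | trans-fused vinyl γ-lactone (C2–O–C9(=O) across C1–C10; C14–OH free) | C=C[C@@H]1OC(=O)[C@H]2CC=C[C@H](O)[C@]12C | intermediate
8 | 1-ethoxyvinyl ketone diol (C9 ketone; C2–OH and C14–OH free; open form of its lactol) | C=C[C@H](O)[C@@]1(C)[C@@H](O)C=CC[C@@H]1C(=O)C(OCC)=C | intermediate
9 | triol enol ether (C2, C9, C14 hydroxyls; 1-ethoxyvinyl group on C9) | C=C[C@H](O)[C@@]1(C)[C@@H](O)C=CC[C@@H]1[C@H](O)C(OCC)=C | intermediate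
10 | triacetate enol ether | C=C[C@H](OC(C)=O)[C@@]1(C)[C@@H](OC(C)=O)C=CC[C@@H]1[C@H](OC(C)=O)C(OCC)=C | intermediate
11 | triacetoxy methyl ketone (2,9,14-triacetate; C8 ketone, C7 methyl) | C=C[C@H](OC(C)=O)[C@@]1(C)[C@@H](OC(C)=O)C=CC[C@@H]1[C@H](OC(C)=O)C(C)=O | intermediate
12 | acrolein | C=CC=O | starting material
13 | 2,3-dibromopropanal | O=CC(Br)CBr | intermediate
14 | 2-bromoacrolein | C=C(Br)C=O | intermediate
15 | (6R)-β-hydroxy ketone (C6 carbinol bearing the 1-bromovinyl group C5/C16; C8 ketone) | C=C[C@H](OC(C)=O)[C@@]1(C)[C@@H](OC(C)=O)C=CC[C@@H]1[C@H](OC(C)=O)C(=O)C[C@@H](O)C(Br)=C | intermediate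
16 | cyclic silyl enol ether: 2,2-di-tert-butyl-4H-1,3,2-dioxasiline with C7=C8 in the ring, 1-bromovinyl on C6, C9 branch on C8 | C=C[C@H](OC(C)=O)[C@@]1(C)[C@@H](OC(C)=O)C=CC[C@@H]1[C@H](OC(C)=O)C2=C[C@H](C(Br)=C)O[Si](C(C)(C)C)(C(C)(C)C)O2 | intermediate
17 | acrylic acid | C=CC(=O)O | starting material
18 | silylene-bridged α-methyl γ-lactone (C7, C8, C17 as in the target; O6 and O8 in the t-Bu2Si ring; cyclohexene C12=C13) | C=C[C@H](OC(C)=O)[C@@]1(C)[C@@H](OC(C)=O)C=CC[C@@H]1[C@H](OC(C)=O)[C@]2(O[Si](C(C)(C)C)(C(C)(C)C)O4)[C@@H](C)C(=O)O[C@H]2[C@@H]4C(Br)=C | intermediate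
19 | enone (C11 ketone conjugated with C12=C13) | C=C[C@H](OC(C)=O)[C@@]1(C)[C@@H](OC(C)=O)C=CC(=O)[C@@H]1[C@H](OC(C)=O)[C@]2(O[Si](C(C)(C)C)(C(C)(C)C)O4)[C@@H](C)C(=O)O[C@H]2[C@@H]4C(Br)=C | intermediate
20 | C11 ketone (saturated cyclohexanone) | C=C[C@H](OC(C)=O)[C@@]1(C)[C@@H](OC(C)=O)CCC(=O)[C@@H]1[C@H](OC(C)=O)[C@]2(O[Si](C(C)(C)C)(C(C)(C)C)O4)[C@@H](C)C(=O)O[C@H]2[C@@H]4C(Br)=C | intermediate
21 | 11,20-epoxide (spiro-epoxide as in the target; silylene in place) | C=C[C@H](OC(C)=O)[C@@]1(C)[C@@H](OC(C)=O)CC[C@@]3(CO3)[C@@H]1[C@H](OC(C)=O)[C@]2(O[Si](C(C)(C)C)(C(C)(C)C)O4)[C@@H](C)C(=O)O[C@H]2[C@@H]4C(Br)=C | intermediate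
22 | seco diol (C6–OH in the position of the target's chlorine; C8–OH free) | C=C[C@H](OC(C)=O)[C@@]1(C)[C@@H](OC(C)=O)CC[C@@]3(CO3)[C@@H]1[C@H](OC(C)=O)[C@]2(O)[C@@H](C)C(=O)O[C@H]2[C@@H](O)C(Br)=C | intermediate
23 | 6-epi chloroacetate (C6 inverted) | C=C[C@H](OC(C)=O)[C@@]1(C)[C@@H](OC(C)=O)CC[C@@]3(CO3)[C@@H]1[C@H](OC(C)=O)[C@]2(O)[C@@H](C)C(=O)O[C@H]2[C@H](OC(=O)CCl)C(Br)=C | intermediate
24 | 6-epi alcohol, seco (C6–OH opposite to the target's C6–Cl) | C=C[C@H](OC(C)=O)[C@@]1(C)[C@@H](OC(C)=O)CC[C@@]3(CO3)[C@@H]1[C@H](OC(C)=O)[C@]2(O)[C@@H](C)C(=O)O[C@H]2[C@H](O)C(Br)=C | intermediate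
25 | alkylborane (B-alkyl-9-BBN at C4; hydroxyl groups drawn free) | C(CB5C6CCCC5CCC6)[C@H](OC(C)=O)[C@@]1(C)[C@@H](OC(C)=O)CC[C@@]3(CO3)[C@@H]1[C@H](OC(C)=O)[C@]2(O)[C@@H](C)C(=O)O[C@H]2[C@H](O)C(Br)=C | intermediate
26 | macrocyclic 6-epi alcohol (target skeleton with C6–OH of opposite configuration in place of Cl) | C=C1CC[C@H](OC(C)=O)[C@@]2(C)[C@@H](OC(C)=O)CC[C@@]3(CO3)[C@@H]2[C@H](OC(C)=O)[C@]2(O)[C@@H](C)C(=O)O[C@H]2[C@@H]1O | intermediate
27 | CNP0104093.2 (6-chloro-5(16)-ene, 11,20-epoxide, 8-hydroxy, 2,9,14-triacetate, 7,8-fused α-methyl γ-lactone) | C=C1CC[C@H](OC(C)=O)[C@@]2(C)[C@@H](OC(C)=O)CC[C@@]3(CO3)[C@@H]2[C@H](OC(C)=O)[C@]2(O)[C@@H](C)C(=O)O[C@H]2[C@H]1Cl | target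

**Totals.** 19 steps in all; longest linear sequence 18 steps (steps 1–7 and 9–19, from crotonaldehyde).

**Steps most likely to fail**

Step 11 (proposed new method). The radical cation may lose its silyl group, the C8 radical may close 6-endo instead of 5-exo, the thiyl radical may add to the vinyl group, or the facial selectivity at C7 may be poor. The fallback uses known chemistry and sets out from 16. A [2+2] cycloaddition with chloro(methyl)ketene (2-chloropropanoyl chloride, Et3N, CH2Cl2, 0 → 40 °C) on the enol ether face trans to the bromovinyl group should give the cis-fused α-chlorocyclobutanone F1 (carbonyl carbon on C7, chlorinated carbon on C8). Regioselective Baeyer–Villiger oxidation (30% H2O2, AcOH, 0 °C), with migration of the non-chlorinated C7 with retention, should give the α-chloro lactone F2. Zinc in acetic acid removes the chlorine (C17 set on protonation and equilibrated with DBU if needed), and the route is rejoined at 18.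

Step 18. Oligomerisation and protodeboronation may outrun closure of the ten-membered ring. The fallback sets out from 24: hydroboration with 9-BBN and iodinolysis (I2, NaOMe) should give the primary iodide F3. A nickel-catalysed reductive cross-electrophile coupling of the alkyl iodide with the vinyl bromide (NiBr2·glyme, 4,4'-di-tert-butyl-2,2'-bipyridine, Mn powder, DMA, high dilution) closes the ring without an organoboron intermediate and comes back to the route at 26.

Step 19. Allylic transposition (SN2' attack giving the primary chloride) or elimination may compete with direct displacement at the hindered C6. The fallback sets out from 26: reductive 1,3-transposition through an allylic diazene (o-nitrobenzenesulfonylhydrazide, PPh3, DEAD, THF, −30 → 23 °C) should give the Δ5(6)-alkene F4 with C16 as a methyl group. An ene-type chlorination (N-chlorosuccinimide, PhSeCl 10 mol%, CH2Cl2, 23 °C) then places chlorine on C6 on the face away from the lactone oxygen and returns the double bond to C5=C16, giving 27 directly.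

**Further compounds**

F1 | step 11 | cis-fused α-chloro-α-methylcyclobutanone on the siladioxane (C19 on C7, C17 on C8; C17 configuration not controlled) | C=C[C@H](OC(C)=O)[C@@]1(C)[C@@H](OC(C)=O)C=CC[C@@H]1[C@H](OC(C)=O)[C@]2(O[Si](C(C)(C)C)(C(C)(C)C)O4)C(C)(Cl)C(=O)[C@H]2[C@@H]4C(Br)=C
F2 | step 11 | α-chloro-α-methyl γ-lactone (17-chloro analogue of 18) | C=C[C@H](OC(C)=O)[C@@]1(C)[C@@H](OC(C)=O)C=CC[C@@H]1[C@H](OC(C)=O)[C@]2(O[Si](C(C)(C)C)(C(C)(C)C)O4)C(C)(Cl)C(=O)O[C@H]2[C@@H]4C(Br)=C
F3 | step 18 | primary iodide (C4–I) of the seco 6-epi alcohol | ICC[C@H](OC(C)=O)[C@@]1(C)[C@@H](OC(C)=O)CC[C@@]3(CO3)[C@@H]1[C@H](OC(C)=O)[C@]2(O)[C@@H](C)C(=O)O[C@H]2[C@H](O)C(Br)=C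
F4 | step 19 | macrocyclic (Z)-Δ5(6)-alkene with C16 methyl (6-deoxy) | C/C=1CC[C@H](OC(C)=O)[C@@]2(C)[C@@H](OC(C)=O)CC[C@@]3(CO3)[C@@H]2[C@H](OC(C)=O)[C@]2(O)[C@@H](C)C(=O)O[C@H]2\C=1
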